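The readings are simulated for substances that don't exist; scatter was added.

In a one-step world every Q lost would appear as D, so I asked how far the gamma run stood from that.

| flask | Q | X | remark | time |
|---|---|---|---|---|
| gamma | 0.055 M | 20 mM (held) | run made earlier |  |
| winter | 0.050 M | 20 mM (held) |  | 3.0 h |
| noon | 0.080 M | 20 mM (held) |  | 2.0 h |

- gamma (time / min: D / %, Q / %): 12.0: 23.1, 61.3; 25.0: 39.2, 30.7; 40.0: 46.8, 13.8; 50.0: 49.1, 8.6; 60.0: 49.7, 6.7

(readings scatter by 0.5 percentage points)

- what was read earlier has a scatter of 0.5 percentage points, one standard deviation
- at the start none of X is in solution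
- a reading of Q is of its free form alone

* which one finishes higher in amount of D, in percent of the Q charged ("neither" within 2 percentage points) (winter / noon / neither)
* amount of D at the end, in percent of the Q charged, winter
* amount of D at the end, in percent of the Q charged, noon

1. I defined Y, the instantaneous yield, as D gained per Q lost. Over the first 12.0 min of gamma it read 59.7 %. From there to 60.0 min it read 48.7 %, lower than the first stretch.

2. Between the midpoints of those stretches, D rose by 13.7 mM. So I kept 8.03 /M as b, the drop in Y per molar of D standing, and froze it.

3. Taken back to zero D, this gives a starting yield Ys of 64.8 %.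

4. On this rule, Y shrinks by the factor exp(−b × Q consumed). As an estimate I froze conversion at gamma's last value, 93.3 %, although winter and noon both run longer than that reading. The final factor is then 0.688 for winter and 0.549 for noon, which is smaller than winter's.

5. Accumulated, D in percent of the charge is Ys(1 − factor)/(b × charge). That gives 50.4 % for winter and 45.5 % for noon, so my reckoning puts winter higher.

6. The forecast differs: noon higher, with 50.5 % for winter and 55 % for noon, holding that “D formation probably has a higher order in Q than the side route”.

7. Winter gave 48.6 % and noon 42.1 %, so winter finished higher. Q + D → G (k = 0.00721 /M/s); Q + J ⇌ D (K = 660 /M, k = 0.0374 /M/s); Q + J ⇌ Z (K = 110 /M, k = 0.0145 /M/s); X ⇌ J, rate k4*(csat - [J]) (kL = 0.00645 /s)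

8. Applied to noon's final D of 33.7 mM, b puts Y at 37.7 %, but at 2.00 h in noon D was being made at 0.300 of the rate at which it was used up, each step taken net. For the neighbour flask, noon charged with 0.048 M of Q, the same b reckons 50.8 %, and that flask gave 51.1 %.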